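**Retrosynthetic overview**

1. The enal junction C=C(CHO) is an aldol-condensation retron and both piperidines are identical (2S,3S,6R). The target is therefore the self-condensation dimer of one aldehyde, 12-[(2R,5S,6S)-5-hydroxy-6-methylpiperidin-2-yl]dodecanal (plausibly also its biogenetic origin); its formyl carbon comes from hydroformylation of a terminal alkene.
2. Each ring is cut at C3–C4 and N1–C6: a formal [3+3] union of an L-alanine-derived N1–C2–C3 unit (benzophenone Schiff-base methyl ester, brought to the aldehyde level in the flask) with a C4–C5–C6 ketone homoenolate (Grignard reagent of a β-bromo ketal carrying the C11 alkenyl chain).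
3. Enabling feature: the vicinal amino alcohol N1–C2–C3–O (imine N and carbonyl O chelate one metal, so C2 sets C3 as threo), together with the 1,4-relation of O3 to C6 and the 1,5-relation of N1 to C6. This γ-hydroxy-δ-amino ketone closes by itself to the six-membered N1=C6 imine; C6 is then set by hydride addition to that imine.
4. Ring order: the piperidine ring is made once, in the monomer (steps 4 and 5); the two rings of the target are copies of it, joined by the final C=C bond formation. There is no other ring.
5. Chain: 11-bromoundec-1-ene plus 3-bromopropanoyl chloride give the C14 bromo ketone, masked as a 5,5-dimethyl-1,3-dioxane.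

Key step: step 4

Remark: ring atoms are numbered N1, C2 (CH3), C3 (OH), C4, C5, C6 (chain) in every intermediate; the target is taken as the free base with the E-enal as drawn.

**Route**

Step 1
Reactants: 1 L-alanine methyl ester hydrochloride; 2 benzophenone imine
Product: 3 methyl (2S)-2-[(diphenylmethylidene)amino]propanoate
Conditions: CH2Cl2, rt, 24 h; filter
Reagents that add atoms: none
Why: Transimination of the amine hydrochloride with the N–H ketimine is driven by precipitation of NH4Cl and gives the N-diphenylmethylene Schiff base under neutral conditions that cannot epimerise C2 (Schiff-base formation by transimination; no new stereocentre).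

Step 2
Reactants: 4 11-bromoundec-1-ene; 5 3-bromopropanoyl chloride
Product: 7 1-bromotetradec-13-en-3-one, via undec-10-enylmagnesium bromide 6 (not isolated)
Conditions: 4, Mg, THF, 40 °C; then added to 5, Fe(acac)3 (3 mol %), THF, −78 °C
Reagents that add atoms: none
Why: Iron-catalysed acylation of the Grignard reagent with the acyl chloride should be far faster at −78 °C than addition to the ketone product, substitution of the primary bromide or dehydrobromination, so the β-bromo ketone should form cleanly (Grignard formation, then Fe(acac)3-catalysed ketone synthesis; no stereocentre).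

Step 3
Reactants: 7 1-bromotetradec-13-en-3-one
Product: 8 2-(2-bromoethyl)-5,5-dimethyl-2-(undec-10-en-1-yl)-1,3-dioxane
Conditions: 2,2-dimethylpropane-1,3-diol, HC(OEt)3, TsOH (cat.), CH2Cl2, rt
Reagents that add atoms: 2,2-dimethylpropane-1,3-diol, OCC(C)(C)CO
Why: Acid-catalysed ketalisation with the orthoformate as water scavenger masks the ketone as a 5,5-dimethyl-1,3-dioxane, the ketal type whose β-magnesio derivative is stable enough to act as a ketone homoenolate equivalent, and it leaves the bromide and the alkene untouched (ketalisation; no stereocentre).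

Step 4
Reactants: 3 methyl (2S)-2-[(diphenylmethylidene)amino]propanoate; 8 2-(2-bromoethyl)-5,5-dimethyl-2-(undec-10-en-1-yl)-1,3-dioxane
Product: 13 (2S,3S)-2-methyl-6-(undec-10-en-1-yl)-2,3,4,5-tetrahydropyridin-3-ol, via dioxanyl Grignard reagent 9 (not isolated), via aluminoxy acetal 10 (not isolated), via threo Schiff-base alcohol 11 (not isolated), via amino ketone 12 (not isolated)
Conditions: 8, Mg, THF, 25 °C (gives 9); 3, iBu2AlH/iBu3Al (1:1), CH2Cl2, −78 °C; then 9 (2.5 equiv), −78 °C → rt; then 1 M HCl, THF, rt; Et2O wash; NaOH to pH 11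
Reagents that add atoms: none
Why: iBu2AlH delivers one hydride to the ester of 3 and the tetrahedral aluminoxy acetal 10 is held by chelation of aluminium between the acetal oxygen and the imine nitrogen, so neither over-reduction nor epimerisation of C2 occurs; when 9 is added, 10 releases the metal-chelated imino aldehyde, whose aldehyde carbon (C3) is attacked by the primary carbanion carbon of 9 (C4) to give 11. The closest known reaction types are the one-flask hydride/organomagnesium reductive alkylation of N-(diphenylmethylene) α-amino esters, which is threo-selective, and the use of β-(1,3-dioxan-2-yl)ethylmagnesium halides as ketone homoenolate equivalents. The new stereocentre C3 is controlled by C2 through the five-membered N–metal–O chelate, the nucleophile entering on the face anti to the C2 methyl group, which should give the threo (2S,3S) amino alcohol. Aqueous HCl then hydrolyses both the Ph2C=N imine and the dioxane ketal, and on basification the δ-amino ketone 12 closes the only ring formed here by 6-exo-trig addition of N1 to the C6 carbonyl and loss of water, giving the endocyclic N1=C6 ketimine; no stereocentre is created in this ring closure. The step needs chemoselectivity (single hydride transfer, attack at the aldehyde and not at the ketimine carbon) and facial selectivity, and both are secured by the diphenylmethylene group, a chelating nitrogen mask that is too hindered to be attacked and falls off in the same acid treatment that unveils the ketone, while the six-membered imine is favoured over the reversible five-membered hemiketal from O3.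

Step 5
Reactants: 13 (2S,3S)-2-methyl-6-(undec-10-en-1-yl)-2,3,4,5-tetrahydropyridin-3-ol
Product: 14 (2S,3S,6R)-2-methyl-6-(undec-10-en-1-yl)piperidin-3-ol
Conditions: NaBH4, MeOH, −40 → 0 °C
Reagents that add atoms: none
Why: Borohydride reduction of the cyclic ketimine should proceed by axial hydride attack on the half-chair in which the C2 methyl group is pseudo-equatorial, on the face anti to the axial C3 hydroxyl and free of 1,3-diaxial hindrance, which sets C6 as R and gives the all-cis piperidine while sparing the terminal alkene (substrate-controlled imine reduction).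

Step 6
Reactants: 14 (2S,3S,6R)-2-methyl-6-(undec-10-en-1-yl)piperidin-3-ol
Product: 15 tert-butyl (2S,3S,6R)-3-hydroxy-2-methyl-6-(undec-10-en-1-yl)piperidine-1-carboxylate
Conditions: Boc2O (3 equiv), Et3N, THF, 60 °C
Reagents that add atoms: di-tert-butyl dicarbonate, CC(C)(C)OC(=O)OC(=O)OC(C)(C)C
Why: Boc2O acylates the secondary amine in preference to the secondary alcohol when no acylation catalyst is present, and the carbamate blocks enamine formation and hydroaminomethylation by the amine in the next two steps (N-Boc protection; no stereocentre).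

Step 7
Reactants: 15 tert-butyl (2S,3S,6R)-3-hydroxy-2-methyl-6-(undec-10-en-1-yl)piperidine-1-carboxylate
Product: 16 tert-butyl (2S,3S,6R)-3-hydroxy-2-methyl-6-(12-oxododecyl)piperidine-1-carboxylate
Conditions: Rh(acac)(CO)2 (1 mol %), Xantphos (2 mol %), CO/H2 (1:1, 10 bar), toluene, 80 °C
Reagents that add atoms: carbon monoxide, [C-]#[O+]
Why: Rhodium-catalysed hydroformylation of the terminal alkene with the wide-bite-angle diphosphine should be strongly linear-selective, placing the formyl carbon at the chain terminus and leaving carbamate and alcohol untouched (hydroformylation; no stereocentre).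

Step 8
Reactants: 16 tert-butyl (2S,3S,6R)-3-hydroxy-2-methyl-6-(12-oxododecyl)piperidine-1-carboxylate (two molecules)
Product: 17 (2E)-14-[(2R,5S,6S)-1-(tert-butoxycarbonyl)-5-hydroxy-6-methylpiperidin-2-yl]-2-{10-[(2R,5S,6S)-1-(tert-butoxycarbonyl)-5-hydroxy-6-methylpiperidin-2-yl]decyl}tetradec-2-enal
Conditions: pyrrolidine (10 mol %), PhCO2H (10 mol %), toluene, 60 °C
Reagents that add atoms: none
Why: Enamine-mediated aldol addition of one molecule of 16 to a second one and dehydration in the same flask should give the 2-alkyl-2-enal, the E isomer being the thermodynamic product because it keeps the formyl group and the β-alkyl chain apart (aldol self-condensation).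

Step 9
Reactants: 17 the bis-Boc enal of step 8
Product: 18 (2E)-14-[(2R,5S,6S)-5-hydroxy-6-methylpiperidin-2-yl]-2-{10-[(2R,5S,6S)-5-hydroxy-6-methylpiperidin-2-yl]decyl}tetradec-2-enal (CNP0177491.1)
Conditions: TFA, CH2Cl2, 0 °C → rt; then cold aq. NaHCO3
Reagents that add atoms: none
Why: Acidolysis of both tert-butyl carbamates (loss of 2-methylpropene and CO2) leaves the enal, the alcohols and all stereocentres unchanged, and cold bicarbonate work-up frees the hindered secondary amines, which should not condense readily with the α-branched enal (Boc removal).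

**Compound list**

1 | L-alanine methyl ester hydrochloride | C[C@H](N)C(=O)OC.Cl | starting material
2 | benzophenone imine (diphenylmethanimine) | N=C(c1ccccc1)c1ccccc1 | starting material
3 | methyl (2S)-2-[(diphenylmethylidene)amino]propanoate | C[C@H](N=C(c1ccccc1)c1ccccc1)C(=O)OC | intermediate
4 | 11-bromoundec-1-ene | C=CCCCCCCCCCBr | starting material
5 | 3-bromopropanoyl chloride | O=C(Cl)CCBr | starting material
6 | undec-10-en-1-ylmagnesium bromide | C=CCCCCCCCCC[Mg]Br | intermediate (not isolated)
7 | 1-bromotetradec-13-en-3-one | BrCCC(=O)CCCCCCCCCC=C | intermediate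
8 | 2-(2-bromoethyl)-5,5-dimethyl-2-(undec-10-en-1-yl)-1,3-dioxane | BrCCC1(CCCCCCCCCC=C)OCC(C)(C)CO1 | intermediate
9 | {2-[5,5-dimethyl-2-(undec-10-en-1-yl)-1,3-dioxan-2-yl]ethyl}magnesium bromide | Br[Mg]CCC1(CCCCCCCCCC=C)OCC(C)(C)CO1 | intermediate (not isolated)
10 | [(2S)-2-[(diphenylmethylidene)amino]-1-methoxypropoxy]bis(2-methylpropyl)aluminium (aluminoxy acetal) | C[C@H](N=C(c1ccccc1)c1ccccc1)C(OC)O[Al](CC(C)C)CC(C)C | intermediate (not isolated)
11 | (2S,3S)-5-[5,5-dimethyl-2-(undec-10-en-1-yl)-1,3-dioxan-2-yl]-2-[(diphenylmethylidene)amino]pentan-3-ol | C[C@H](N=C(c1ccccc1)c1ccccc1)[C@@H](O)CCC1(CCCCCCCCCC=C)OCC(C)(C)CO1 | intermediate (not isolated)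
12 | (2S,3S)-2-amino-3-hydroxyheptadec-16-en-6-one | C[C@H](N)[C@@H](O)CCC(=O)CCCCCCCCCC=C | intermediate (not isolated)
13 | (2S,3S)-2-methyl-6-(undec-10-en-1-yl)-2,3,4,5-tetrahydropyridin-3-ol | C[C@@H]1N=C(CCCCCCCCCC=C)CC[C@@H]1O | intermediate
14 | (2S,3S,6R)-2-methyl-6-(undec-10-en-1-yl)piperidin-3-ol | C[C@@H]1N[C@H](CCCCCCCCCC=C)CC[C@@H]1O | intermediate
15 | tert-butyl (2S,3S,6R)-3-hydroxy-2-methyl-6-(undec-10-en-1-yl)piperidine-1-carboxylate | C[C@@H]1N(C(=O)OC(C)(C)C)[C@H](CCCCCCCCCC=C)CC[C@@H]1O | intermediate
16 | tert-butyl (2S,3S,6R)-3-hydroxy-2-methyl-6-(12-oxododecyl)piperidine-1-carboxylate | C[C@@H]1N(C(=O)OC(C)(C)C)[C@H](CCCCCCCCCCCC=O)CC[C@@H]1O | intermediate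
17 | (2E)-14-[(2R,5S,6S)-1-(tert-butoxycarbonyl)-5-hydroxy-6-methylpiperidin-2-yl]-2-{10-[(2R,5S,6S)-1-(tert-butoxycarbonyl)-5-hydroxy-6-methylpiperidin-2-yl]decyl}tetradec-2-enal | C[C@@H]1N(C(=O)OC(C)(C)C)[C@H](CCCCCCCCCCC/C=C(/C=O)CCCCCCCCCC[C@@H]2CC[C@H](O)[C@H](C)N2C(=O)OC(C)(C)C)CC[C@@H]1O | intermediate
18 | (2E)-14-[(2R,5S,6S)-5-hydroxy-6-methylpiperidin-2-yl]-2-{10-[(2R,5S,6S)-5-hydroxy-6-methylpiperidin-2-yl]decyl}tetradec-2-enal (CNP0177491.1) | C[C@@H]1N[C@H](CCCCCCCCCCC/C=C(/C=O)CCCCCCCCCC[C@@H]2CC[C@H](O)[C@H](C)N2)CC[C@@H]1O | target

**Step count**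

Total: 9 steps. Longest linear sequence: 8 steps (4 → 7 → 8 → 13 → 14 → 15 → 16 → 17 → 18; steps 2 to 9).

**Steps most likely to fail, with fallbacks**

Step 4. The risk is loss of facial selectivity in the Grignard addition when a non-chelated pathway competes, made worse by slow decay of the β-magnesio ketal, so that the C3 epimer is carried along. The fallback sets out from 15 and comes back at 15. Because C6 is set by C2 alone, the epimeric material is taken through steps 5 and 6 unchanged. The mixture of 15 and its C3 epimer is then oxidised with 2-iodoxybenzoic acid (EtOAc, 70 °C) to the single ketone tert-butyl (2S,6R)-2-methyl-3-oxo-6-(undec-10-en-1-yl)piperidine-1-carboxylate F1. LiBH(s-Bu)3 (THF, −78 °C) should then add hydride on the face anti to the C2 methyl group, which the N-Boc group holds axial by A(1,3) strain, and return 15 as one diastereomer. Ring-controlled ketone reduction thus replaces acyclic chelation control.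

Step 8. The risk is over-condensation, the product enal re-entering dienamine chemistry and taking up further aldehyde, or stalling in the aldol/retro-aldol equilibrium. The fallback sets out from 16 and comes back at 17; the C=C bond is made by Wittig olefination instead of dehydration. α-Bromination of 16 (NBS, DL-proline cat., CH2Cl2, 0 °C) should give tert-butyl (2S,3S,6R)-6-(11-bromo-12-oxododecyl)-3-hydroxy-2-methylpiperidine-1-carboxylate F2 as a mixture of epimers at the brominated carbon. PPh3 (toluene, 60 °C) should convert it into {12-[(2R,5S,6S)-1-(tert-butoxycarbonyl)-5-hydroxy-6-methylpiperidin-2-yl]-1-oxododecan-2-yl}triphenylphosphonium bromide F3. Aqueous NaOH/CH2Cl2 should then give the formyl-stabilised ylide tert-butyl (2S,3S,6R)-3-hydroxy-2-methyl-6-[12-oxo-11-(triphenyl-λ5-phosphanylidene)dodecyl]piperidine-1-carboxylate F4. Heating F4 with a second equivalent of 16 (toluene, 90 °C) should give 17, stabilised ylides of this kind favouring the E-enal.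

Step 2. The risk is dehydrobromination of the β-bromo ketone (or of the acyl chloride) by the basic organomagnesium reagent, followed by conjugate addition to the vinyl ketone, and double addition to the acyl chloride. The fallback sets out from 4 and comes back at 8. The Grignard reagent 6 made from 4 is added to acrolein (THF, −78 °C) to give tetradeca-1,13-dien-3-ol F5. MnO2 (CH2Cl2, rt) should oxidise the allylic alcohol to tetradeca-1,13-dien-3-one F6. Me3SiBr (CH2Cl2, 0 °C), then 2,2-dimethylpropane-1,3-diol and TsOH (cat.), should effect conjugate hydrobromination and ketalisation in one flask to give 8. The β-bromo ketone is then never exposed to a base, and the isolated alkene should not react under these conditions.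

**Further compounds**

F1 | step 4 | tert-butyl (2S,6R)-2-methyl-3-oxo-6-(undec-10-en-1-yl)piperidine-1-carboxylate | C[C@@H]1N(C(=O)OC(C)(C)C)[C@H](CCCCCCCCCC=C)CCC1=O
F2 | step 8 | tert-butyl (2S,3S,6R)-6-(11-bromo-12-oxododecyl)-3-hydroxy-2-methylpiperidine-1-carboxylate | C[C@@H]1N(C(=O)OC(C)(C)C)[C@H](CCCCCCCCCCC(Br)C=O)CC[C@@H]1O
F3 | step 8 | {12-[(2R,5S,6S)-1-(tert-butoxycarbonyl)-5-hydroxy-6-methylpiperidin-2-yl]-1-oxododecan-2-yl}triphenylphosphonium bromide | C[C@@H]1N(C(=O)OC(C)(C)C)[C@H](CCCCCCCCCCC(C=O)[P+](c2ccccc2)(c2ccccc2)c2ccccc2)CC[C@@H]1O.[Br-]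
F4 | step 8 | tert-butyl (2S,3S,6R)-3-hydroxy-2-methyl-6-[12-oxo-11-(triphenyl-λ5-phosphanylidene)dodecyl]piperidine-1-carboxylate | C[C@@H]1N(C(=O)OC(C)(C)C)[C@H](CCCCCCCCCCC(C=O)=P(c2ccccc2)(c2ccccc2)c2ccccc2)CC[C@@H]1O
F5 | step 2 | tetradeca-1,13-dien-3-ol | C=CC(O)CCCCCCCCCC=C
F6 | step 2 | tetradeca-1,13-dien-3-one | C=CC(=O)CCCCCCCCCC=C
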